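Assumption: compounds 1, 2, 7, 8 and 11 are bought, 1 and 8 as single (R) enantiomers; side-chain carbons are called C1′ to C13′, counted from the lactone ring.

**Retrosynthetic overview**
1. Target 15 ⇒ bis-ether 13 (8-OMe, 6′-OBn) by one chelation-controlled BCl3 deprotection.
2. 13 ⇒ C4′–C5′ ketone bond: thiol ester 6 plus the B-alkyl borane of alkene 10 (Liebeskind–Srogl coupling, no Grignard chemistry near the lactone).
3. 10 ⇒ key step: 2,4-dimethoxybenzoic acid 7 plus (R)-epoxide 8 by carboxylate-directed C–H alkylation/lactonisation (replaces the usual lateral lithiation of an orsellinate); C3 comes directly from the epoxide.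
4. 6 ⇒ methyl (R)-glycidate 1 plus hexyl Grignard 2 (sets C6′).
5. Ring order: ring A (arene) is bought; ring B (δ-lactone) is the only ring made, in step 4.

**Route**

Step 1
Reactants: 1 methyl (R)-oxirane-2-carboxylate (methyl (R)-glycidate); 2 hexylmagnesium bromide
Product: 4 methyl (R)-2-hydroxynonanoate, via bromomagnesium alkoxide 3 (not isolated)
Conditions: 2 (1.3 equiv), CuBr·SMe2 (10 mol%), THF, –78 → –40 °C; then 1 M HCl
Reagents that add atoms: hexylmagnesium bromide (compound 2), CCCCCC[Mg]Br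
Why: Copper-catalysed Grignard opening of an α,β-epoxy ester (SN2 at the unhindered C3 methylene, faster than carbonyl addition at low temperature) never touches the C2–O bond, so the (R) centre of 1 becomes the (R) carbinol of 4.

Step 2
Reactants: 4 methyl (R)-2-hydroxynonanoate
Product: 5 methyl (R)-2-(benzyloxy)nonanoate
Conditions: BnOC(=NH)CCl3 (1.5 equiv), TfOH (5 mol%), CH2Cl2/cyclohexane, 0 °C → rt
Reagents that add atoms: benzyl 2,2,2-trichloroacetimidate, N=C(OCc1ccccc1)C(Cl)(Cl)Cl
Why: Acid-catalysed O-benzylation with a trichloroacetimidate is non-basic, so the enolisable α-stereocentre is not epimerised.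

Step 3
Reactants: 5 methyl (R)-2-(benzyloxy)nonanoate
Product: 6 S-phenyl (R)-2-(benzyloxy)nonanethioate
Conditions: PhSH, AlMe3 (1:1, premixed, 2 equiv), CH2Cl2, 0 °C → rt; then 1 M HCl
Reagents that add atoms: thiophenol, Sc1ccccc1
Why: Acyl substitution of a methyl ester by an aluminium thiolate (Me2AlSPh) is driven by the strong Al–O bond and runs under Lewis-acidic, non-enolising conditions, so the α-benzyloxy centre is retained.

Step 4
Reactants: 7 2,4-dimethoxybenzoic acid; 8 (R)-2-(but-3-en-1-yl)oxirane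
Product: 10 (R)-3-(but-3-en-1-yl)-6,8-dimethoxyisochroman-1-one, via hydroxy acid 9 (not isolated)
Conditions: 8 (2 equiv), Pd(OAc)2 (5 mol%), Ac-Val-OH (10 mol%), KOAc (1 equiv), (CF3)2CHOH, 75 °C, 24 h
Reagents that add atoms: none
Why: Carboxylate-directed ortho C–H palladation by divalent palladium at C6 (the only ortho C–H of 7), redox-neutral SN2-type opening of the epoxide at its terminal CH2 and lactonisation of 9 build ring B in one operation (C–H alkylation/lactonisation), and since the C–O bond at the epoxide stereocentre is never broken, the (R) configuration of 8 becomes C3 of 10 unchanged.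

Step 5
Reactants: 10 (R)-3-(but-3-en-1-yl)-6,8-dimethoxyisochroman-1-one; 11 9-borabicyclo[3.3.1]nonane (9-BBN); 6 S-phenyl (R)-2-(benzyloxy)nonanethioate
Product: 13 (R)-3-[(R)-6-(benzyloxy)-5-oxotridecyl]-6,8-dimethoxyisochroman-1-one, via B-alkyl-9-BBN adduct 12 (not isolated)
Conditions: 10 (1.3 equiv), 11 (1.4 equiv), THF, 0 °C → rt; then 6 (1.0 equiv), Pd(PPh3)4 (5 mol%), Cu(O2CC4H3S) (copper thiophene-2-carboxylate, 1.5 equiv), Cs2CO3 (1.5 equiv), THF, 45 °C
Reagents that add atoms: none
Why: Anti-Markovnikov hydroboration of the terminal alkene by 9-BBN (much faster than attack on the aryl lactone) followed by Liebeskind–Srogl coupling of the B-alkyl borane with the thiol ester (zerovalent palladium catalyst, copper carboxylate as thiolate scavenger) gives the ketone without over-addition and forms no new stereocentre.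

Step 6
Reactants: 13 (R)-3-[(R)-6-(benzyloxy)-5-oxotridecyl]-6,8-dimethoxyisochroman-1-one
Product: 15 (R)-8-hydroxy-3-[(R)-6-hydroxy-5-oxotridecyl]-6-methoxyisochroman-1-one (target), via bis(dichloroboryl) ester 14 (not isolated)
Conditions: BCl3 (5 equiv), C6HMe5 (3 equiv), CH2Cl2, –78 → 0 °C; then H2O
Reagents that add atoms: none
Why: Chelation-controlled Lewis-acid ether cleavage: BCl3 removes the methyl group peri to the lactone carbonyl and the benzyl group next to the ketone (benzyl cation trapped by pentamethylbenzene) but leaves the unchelated 6-OMe, the lactone and both stereocentres; water hydrolyses 14.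

**Compound list**
1 | methyl (R)-oxirane-2-carboxylate | COC(=O)[C@H]1CO1 | starting material
2 | hexylmagnesium bromide | CCCCCC[Mg]Br | starting material
3 | bromomagnesium (R)-1-methoxy-1-oxononan-2-olate | CCCCCCC[C@@H](O[Mg]Br)C(=O)OC | intermediate
4 | methyl (R)-2-hydroxynonanoate | CCCCCCC[C@@H](O)C(=O)OC | intermediate
5 | methyl (R)-2-(benzyloxy)nonanoate | CCCCCCC[C@@H](OCc1ccccc1)C(=O)OC | intermediate
6 | S-phenyl (R)-2-(benzyloxy)nonanethioate | CCCCCCC[C@@H](OCc1ccccc1)C(=O)Sc1ccccc1 | intermediate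
7 | 2,4-dimethoxybenzoic acid | COc1ccc(C(=O)O)c(OC)c1 | starting material
8 | (R)-2-(but-3-en-1-yl)oxirane | C=CCC[C@@H]1CO1 | starting material
9 | 2-[(R)-2-hydroxyhex-5-en-1-yl]-4,6-dimethoxybenzoic acid | C=CCC[C@@H](O)Cc1cc(OC)cc(OC)c1C(=O)O | intermediate
10 | (R)-3-(but-3-en-1-yl)-6,8-dimethoxyisochroman-1-one | C=CCC[C@@H]1Cc2cc(OC)cc(OC)c2C(=O)O1 | intermediate
11 | 9-borabicyclo[3.3.1]nonane | B1C2CCCC1CCC2 | starting material
12 | (R)-3-[4-(9-borabicyclo[3.3.1]nonan-9-yl)butyl]-6,8-dimethoxyisochroman-1-one | C1CCC2CCCC1B2CCCC[C@@H]1Cc2cc(OC)cc(OC)c2C(=O)O1 | intermediate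
13 | (R)-3-[(R)-6-(benzyloxy)-5-oxotridecyl]-6,8-dimethoxyisochroman-1-one | CCCCCCC[C@@H](OCc1ccccc1)C(=O)CCCC[C@@H]1Cc2cc(OC)cc(OC)c2C(=O)O1 | intermediate
14 | (R)-8-(dichloroboryloxy)-3-[(R)-6-(dichloroboryloxy)-5-oxotridecyl]-6-methoxyisochroman-1-one | CCCCCCC[C@@H](OB(Cl)Cl)C(=O)CCCC[C@@H]1Cc2cc(OC)cc(OB(Cl)Cl)c2C(=O)O1 | intermediate
15 | (R)-8-hydroxy-3-[(R)-6-hydroxy-5-oxotridecyl]-6-methoxyisochroman-1-one | CCCCCCC[C@@H](O)C(=O)CCCC[C@@H]1Cc2cc(OC)cc(O)c2C(=O)O1 | target

**Step count**
Total steps: 6. Longest linear sequence: 5 (steps 1, 2, 3, 5, 6); step 4 is a one-step branch.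

**Three steps most likely to fail**

Step 4. The pendant alkene may intercept the aryl–palladium species, or acid-promoted opening of the epoxide may outrun C–H activation. The fallback closes ring B by carbonylation instead of C–H activation; it sets out from 8 and comes back at 10. Copper-catalysed opening of 8 with 3,5-dimethoxyphenylmagnesium bromide (CuBr·SMe2 cat., THF, –30 °C) gives (R)-1-(3,5-dimethoxyphenyl)hex-5-en-2-ol F1 with the stereocentre untouched. NBS in MeCN at 0 °C brominates the very electron-rich ring ortho to the side chain and para to a methoxy group, giving (R)-1-(2-bromo-3,5-dimethoxyphenyl)hex-5-en-2-ol F2. Carbonylative lactonisation (CO 1 atm, Pd(OAc)2, Xantphos, Et3N, toluene, 90 °C) then gives 10.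

Step 5. The α-benzyloxy thiol ester may epimerise under Cs2CO3, or the B-alkyl transfer may be slow. The fallback makes the same C–C skeleton by olefin metathesis; it sets out from 5 and 10 and comes back at 13. Ester 5 with MeNHOMe·HCl and iPrMgCl (THF, –20 °C) gives (R)-2-(benzyloxy)-N-methoxy-N-methylnonanamide F3. Vinylmagnesium bromide (THF, 0 °C, acidic quench) converts it into (R)-4-(benzyloxy)undec-1-en-3-one F4. Cross-metathesis of F4 with 10 (second-generation Grubbs catalyst, 5 mol%, CH2Cl2, 40 °C) gives (R)-3-[(R,E)-6-(benzyloxy)-5-oxotridec-3-en-1-yl]-6,8-dimethoxyisochroman-1-one F5. Hydrogenation of the enone C=C only (H2 1 atm, RhCl(PPh3)3, benzene/EtOH, benzyl ether untouched) returns to 13.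

Step 6. Debenzylation of the alkyl benzyl ether may be incomplete, or the freed α-hydroxy ketone may isomerise under the Lewis acid. The fallback separates the two cleavages and uses a reductive method for the first; it sets out from 13 and comes back at 15. Hydrogenolysis (H2, Pd(OH)2/C, EtOAc, rt) gives (R)-3-[(R)-6-hydroxy-5-oxotridecyl]-6,8-dimethoxyisochroman-1-one F6. MgI2·OEt2 (THF, 50 °C) then cleaves only the methoxy group chelated to the lactone carbonyl and gives 15.

**Further compounds**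
F1 | step 4 | (R)-1-(3,5-dimethoxyphenyl)hex-5-en-2-ol | C=CCC[C@@H](O)Cc1cc(OC)cc(OC)c1
F2 | step 4 | (R)-1-(2-bromo-3,5-dimethoxyphenyl)hex-5-en-2-ol | C=CCC[C@@H](O)Cc1cc(OC)cc(OC)c1Br
F3 | step 5 | (R)-2-(benzyloxy)-N-methoxy-N-methylnonanamide | CCCCCCC[C@@H](OCc1ccccc1)C(=O)N(C)OC
F4 | step 5 | (R)-4-(benzyloxy)undec-1-en-3-one | CCCCCCC[C@@H](OCc1ccccc1)C(=O)C=C
F5 | step 5 | (R)-3-[(R,E)-6-(benzyloxy)-5-oxotridec-3-en-1-yl]-6,8-dimethoxyisochroman-1-one | CCCCCCC[C@@H](OCc1ccccc1)C(=O)/C=C/CC[C@@H]1Cc2cc(OC)cc(OC)c2C(=O)O1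
F6 | step 6 | (R)-3-[(R)-6-hydroxy-5-oxotridecyl]-6,8-dimethoxyisochroman-1-one | CCCCCCC[C@@H](O)C(=O)CCCC[C@@H]1Cc2cc(OC)cc(OC)c2C(=O)O1
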